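**Retrosynthetic overview**

- Last C–C bond: the ArCH2–Ar bond between the central ring (B) and the carbinol-bearing ring (C), made by an sp3–sp2 Suzuki–Miyaura coupling of a benzylic chloride (rings A–O–B plus CH2, 18 skeletal atoms) with an aryl boronate (ring C plus side chain, 16 skeletal atoms). Global O-debenzylation follows.
- Benzylic chloride fragment: Ullmann coupling of orcinol with O-benzyl-3-bromo-5-methylphenol (both from 3-bromotoluene), then OH-directed ortho-formylation to place the benzylic carbon between OH and CH3.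
- Boronate fragment: 3-chlorophenol, Fries rearrangement, CBS reduction, carbamate, then stereospecific lithiation–borylation with 4-methylpentyl-Bpin to set the (R)-tertiary carbinol; ArCl to ArBpin.
- No ring is constructed. All three benzene rings are bought as simple arenes; assembly order is A–O–B first, then B–CH2–C.

Assumption: acetyl chloride and paraformaldehyde (which supply skeletal carbons) are treated as starting materials; benzyl bromide, boron reagents, the carbamoyl chloride and oxidants are reagents. The stereocentre in the given SMILES is (R) (OH > aryl > CH2 chain > CH3).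

**Fragment A–B (benzylic chloride)**

Step 1
Reactants: 1, 3-bromotoluene
Product: 2, 3-bromo-5-methylphenol
Conditions: [Ir(OMe)(cod)]2 (1 mol%), dtbpy, B2pin2, hexane, 60–80 °C; then Oxone, acetone/H2O, rt (one pot)
Reagents that add atoms: Oxone (potassium peroxymonosulfate), OOS(=O)(=O)[O-].[K+] (phenol oxygen)
Why: Sterically controlled Ir-catalysed C–H borylation of a 1,3-disubstituted arene occurs only at the mutually meta C5–H, and the ArBpin is oxidised in situ to the phenol with C–Br untouched (C–H borylation/oxidation).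

Step 2
Reactants: 2, 3-bromo-5-methylphenol
Product: 3, 1-(benzyloxy)-3-bromo-5-methylbenzene
Conditions: BnBr, K2CO3, acetone, reflux
Reagents that add atoms: benzyl bromide, BrCc1ccccc1
Why: Williamson O-benzylation of the phenoxide.

Step 3
Reactants: 2, 3-bromo-5-methylphenol
Product: 4, orcinol (5-methylbenzene-1,3-diol)
Conditions: Pd(dppf)Cl2 (3 mol%), B2pin2, KOAc, dioxane, 90 °C; then H2O2, aq NaOH, 0 °C to rt; acidify
Reagents that add atoms: hydrogen peroxide, OO (second phenol oxygen)
Why: Miyaura borylation of the aryl bromide (KOAc is too weak to trigger C–O coupling of the free phenol) followed by peroxide oxidation of the ArBpin.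

Step 4
Reactants: 3, 1-(benzyloxy)-3-bromo-5-methylbenzene; 4, orcinol (3 equiv)
Product: 5, 3-[3-(benzyloxy)-5-methylphenoxy]-5-methylphenol
Conditions: CuI (10 mol%), picolinic acid (20 mol%), K3PO4, DMSO, 90 °C, N2
Reagents that add atoms: none
Why: Ligand-accelerated Ullmann diaryl ether synthesis; excess of the symmetric diol suppresses double arylation and leaves one free OH on ring B.

Step 5
Reactants: 5, 3-[3-(benzyloxy)-5-methylphenoxy]-5-methylphenol; 6, paraformaldehyde
Product: 7, 4-[3-(benzyloxy)-5-methylphenoxy]-2-hydroxy-6-methylbenzaldehyde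
Conditions: MgCl2 (anhydrous), Et3N, (CH2O)n, MeCN, reflux
Reagents that add atoms: none (formyl carbon comes from 6)
Why: Casnati–Skattebøl magnesium-phenoxide ortho-formylation reacts only ortho to the free OH (ring A is etherified) and, as is usual for resorcinol monoethers, should favour the site para to the second oxygen (next to CH3) over the site between the two oxygens.

Step 6
Reactants: 7, 4-[3-(benzyloxy)-5-methylphenoxy]-2-hydroxy-6-methylbenzaldehyde
Product: 8, 2-(benzyloxy)-4-[3-(benzyloxy)-5-methylphenoxy]-6-methylbenzaldehyde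
Conditions: BnBr, K2CO3, DMF, 60 °C
Reagents that add atoms: benzyl bromide, BrCc1ccccc1
Why: Williamson etherification of the chelated phenol, which removes the o-quinone-methide liability before benzylic activation.

Step 7
Reactants: 8, 2-(benzyloxy)-4-[3-(benzyloxy)-5-methylphenoxy]-6-methylbenzaldehyde
Product: 9, {2-(benzyloxy)-4-[3-(benzyloxy)-5-methylphenoxy]-6-methylphenyl}methanol
Conditions: NaBH4, THF/MeOH, 0 °C
Reagents that add atoms: none
Why: Borohydride reduction of the aldehyde; ethers are inert.

Step 8
Reactants: 9, {2-(benzyloxy)-4-[3-(benzyloxy)-5-methylphenoxy]-6-methylphenyl}methanol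
Product: 10, 1-(benzyloxy)-5-[3-(benzyloxy)-5-methylphenoxy]-2-(chloromethyl)-3-methylbenzene
Conditions: MsCl, Et3N, LiCl, THF, 0 °C to rt; used crude immediately
Reagents that add atoms: lithium chloride, [Li+].[Cl-] (chloride; MsCl is also a chloride source)
Why: Mesylation with in situ chloride displacement under non-acidic conditions; the electron-rich benzylic mesylate collapses readily to the chloride.

**Fragment C (aryl boronate)**

Step 9
Reactants: 11, 3-chlorophenol; 12, acetyl chloride
Product: 13, 3-chlorophenyl acetate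
Conditions: Et3N, CH2Cl2, 0 °C to rt
Reagents that add atoms: none (acetyl comes from 12)
Why: Simple O-acylation of the phenol.

Step 10
Reactants: 13, 3-chlorophenyl acetate
Product: 14, 1-(4-chloro-2-hydroxyphenyl)ethanone
Conditions: AlCl3 (1.5–2 equiv), neat, 150 °C; aq HCl work-up
Reagents that add atoms: none
Why: High-temperature, ortho-selective Fries rearrangement places the acyl group at the less hindered ortho position (para to Cl), giving the chelated o-hydroxyacetophenone.

Step 11
Reactants: 14, 1-(4-chloro-2-hydroxyphenyl)ethanone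
Product: 15, 1-[2-(benzyloxy)-4-chlorophenyl]ethanone
Conditions: BnBr, K2CO3, DMF, 60 °C
Reagents that add atoms: benzyl bromide, BrCc1ccccc1
Why: Williamson etherification of the chelated phenol.

Step 12
Reactants: 15, 1-[2-(benzyloxy)-4-chlorophenyl]ethanone
Product: 16, (S)-1-[2-(benzyloxy)-4-chlorophenyl]ethanol
Conditions: (R)-Me-CBS (10 mol%), BH3·SMe2, THF, 0 °C, slow ketone addition
Reagents that add atoms: none
Why: Corey–Bakshi–Shibata reduction; the (R)-oxazaborolidine delivers hydride to the face that gives the (S)-aryl methyl carbinol (aryl as the large group).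

Step 13
Reactants: 16, (S)-1-[2-(benzyloxy)-4-chlorophenyl]ethanol
Product: 17, (S)-1-[2-(benzyloxy)-4-chlorophenyl]ethyl N,N-diisopropylcarbamate
Conditions: iPr2NCOCl, Et3N, toluene, reflux
Reagents that add atoms: N,N-diisopropylcarbamoyl chloride, CC(C)N(C(C)C)C(=O)Cl
Why: O-carbamoylation does not touch the stereocentre and installs the group that directs lithiation and later acts as the leaving group.

Step 14
Reactants: 18, 1-bromo-4-methylpentane
Product: 19, 4,4,5,5-tetramethyl-2-(4-methylpentyl)-1,3,2-dioxaborolane
Conditions: Mg, THF; then iPrOBpin, −78 °C to rt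
Reagents that add atoms: 2-isopropoxy-4,4,5,5-tetramethyl-1,3,2-dioxaborolane, CC(C)OB1OC(C)(C)C(C)(C)O1
Why: Grignard formation and trapping with the alkoxyboronate gives the primary alkyl pinacol boronate.

Step 15
Reactants: 17, (S)-carbamate; 19, 4-methylpentyl-Bpin (1.5 equiv)
Product: 20, (R)-2-[2-(benzyloxy)-4-chlorophenyl]-6-methylheptan-2-ol
Conditions: s-BuLi (1.2 equiv), Et2O, −78 °C, 1 h; 19, −78 °C, 1 h; MgBr2·OEt2/MeOH, warm to rt; then NaOH/H2O2, THF, 0 °C to rt
Reagents that add atoms: hydrogen peroxide, OO (hydroxyl oxygen)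
Why: Hoppe–Aggarwal lithiation–borylation: carbamate-directed benzylic deprotonation and boronate formation occur with retention, the 1,2-metallate shift expels the carbamate with inversion, and oxidation is stereoretentive, so the (S)-carbamate gives the (R)-tertiary alcohol; the aryl chloride does not exchange with s-BuLi at −78 °C.

Step 16
Reactants: 20, (R)-2-[2-(benzyloxy)-4-chlorophenyl]-6-methylheptan-2-ol
Product: 21, (R)-2-[2-(benzyloxy)-4-(4,4,5,5-tetramethyl-1,3,2-dioxaborolan-2-yl)phenyl]-6-methylheptan-2-ol
Conditions: B2pin2, Pd2(dba)3 (2 mol%), XPhos (8 mol%), KOAc, dioxane, 100 °C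
Reagents that add atoms: bis(pinacolato)diboron, CC1(C)OB(OC1(C)C)B1OC(C)(C)C(C)(C)O1
Why: Miyaura borylation of the aryl chloride with a bulky biarylphosphine; the weak acetate base leaves the tertiary benzylic alcohol and benzyl ether untouched.

**Coupling and deprotection**

Step 17
Reactants: 10, benzylic chloride; 21, aryl boronate
Product: 22, (R)-2-{2-(benzyloxy)-4-[(2-(benzyloxy)-4-[3-(benzyloxy)-5-methylphenoxy]-6-methylphenyl)methyl]phenyl}-6-methylheptan-2-ol
Conditions: Pd(dppf)Cl2·CH2Cl2 (5 mol%), K3PO4, THF/H2O (10:1), 65 °C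
Reagents that add atoms: none
Why: sp3–sp2 Suzuki–Miyaura coupling; oxidative addition into the benzylic C–Cl bond is fast, there is no β-hydrogen, and the basic conditions do not ionise the tertiary carbinol.

Step 18
Reactants: 22, tri-O-benzyl ether
Product: 23, 2-({3-hydroxy-4-[(2R)-2-hydroxy-6-methylheptan-2-yl]phenyl}methyl)-5-(3-hydroxy-5-methylphenoxy)-3-methylphenol (target)
Conditions: H2 (1 atm), 10% Pd/C, EtOAc (solid NaHCO3 buffer), rt; stop at full conversion
Reagents that add atoms: none
Why: Catalytic hydrogenolysis removes the three aryl benzyl ethers; under neutral, acid-free conditions the diarylmethane, diaryl ether and tertiary benzylic alcohol (stereocentre) should be unaffected.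

**Compound list**

1 | 3-bromotoluene | Cc1cccc(Br)c1 | starting material
2 | 3-bromo-5-methylphenol | Cc1cc(O)cc(Br)c1 | intermediate
3 | 1-(benzyloxy)-3-bromo-5-methylbenzene | Cc1cc(Br)cc(OCc2ccccc2)c1 | intermediate
4 | orcinol (5-methylbenzene-1,3-diol) | Cc1cc(O)cc(O)c1 | intermediate
5 | 3-[3-(benzyloxy)-5-methylphenoxy]-5-methylphenol | Cc1cc(O)cc(Oc2cc(C)cc(OCc3ccccc3)c2)c1 | intermediate
6 | paraformaldehyde (monomer shown) | C=O | starting material
7 | 4-[3-(benzyloxy)-5-methylphenoxy]-2-hydroxy-6-methylbenzaldehyde | O=Cc1c(C)cc(Oc2cc(C)cc(OCc3ccccc3)c2)cc1O | intermediate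
8 | 2-(benzyloxy)-4-[3-(benzyloxy)-5-methylphenoxy]-6-methylbenzaldehyde | O=Cc1c(C)cc(Oc2cc(C)cc(OCc3ccccc3)c2)cc1OCc1ccccc1 | intermediate
9 | {2-(benzyloxy)-4-[3-(benzyloxy)-5-methylphenoxy]-6-methylphenyl}methanol | OCc1c(C)cc(Oc2cc(C)cc(OCc3ccccc3)c2)cc1OCc1ccccc1 | intermediate
10 | 1-(benzyloxy)-5-[3-(benzyloxy)-5-methylphenoxy]-2-(chloromethyl)-3-methylbenzene | ClCc1c(C)cc(Oc2cc(C)cc(OCc3ccccc3)c2)cc1OCc1ccccc1 | intermediate
11 | 3-chlorophenol | Oc1cccc(Cl)c1 | starting material
12 | acetyl chloride | CC(=O)Cl | starting material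
13 | 3-chlorophenyl acetate | CC(=O)Oc1cccc(Cl)c1 | intermediate
14 | 1-(4-chloro-2-hydroxyphenyl)ethanone | CC(=O)c1ccc(Cl)cc1O | intermediate
15 | 1-[2-(benzyloxy)-4-chlorophenyl]ethanone | CC(=O)c1ccc(Cl)cc1OCc1ccccc1 | intermediate
16 | (S)-1-[2-(benzyloxy)-4-chlorophenyl]ethanol | C[C@H](O)c1ccc(Cl)cc1OCc1ccccc1 | intermediate
17 | (S)-1-[2-(benzyloxy)-4-chlorophenyl]ethyl N,N-diisopropylcarbamate | C[C@H](OC(=O)N(C(C)C)C(C)C)c1ccc(Cl)cc1OCc1ccccc1 | intermediate
18 | 1-bromo-4-methylpentane | CC(C)CCCBr | starting material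
19 | 4,4,5,5-tetramethyl-2-(4-methylpentyl)-1,3,2-dioxaborolane | CC(C)CCCB1OC(C)(C)C(C)(C)O1 | intermediate
20 | (R)-2-[2-(benzyloxy)-4-chlorophenyl]-6-methylheptan-2-ol | Clc1ccc([C@](C)(O)CCCC(C)C)c(OCc2ccccc2)c1 | intermediate
21 | (R)-2-[2-(benzyloxy)-4-(pinacolboryl)phenyl]-6-methylheptan-2-ol | CC1(C)OB(c2ccc([C@](C)(O)CCCC(C)C)c(OCc3ccccc3)c2)OC1(C)C | intermediate
22 | (R)-tri-O-benzyl coupled product | Cc1cc(OCc2ccccc2)cc(Oc2cc(C)c(Cc3ccc([C@](C)(O)CCCC(C)C)c(OCc4ccccc4)c3)c(OCc3ccccc3)c2)c1 | intermediate
23 | 2-({3-hydroxy-4-[(2R)-2-hydroxy-6-methylheptan-2-yl]phenyl}methyl)-5-(3-hydroxy-5-methylphenoxy)-3-methylphenol | Cc1cc(O)cc(Oc2cc(C)c(Cc3ccc([C@](C)(O)CCCC(C)C)c(O)c3)c(O)c2)c1 | target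

**Totals**

Total steps: 18.
Longest linear sequence: 9 steps (steps 1, 2, 4, 5, 6, 7, 8, 17, 18; the ring C branch 9, 10, 11, 12, 13, 15, 16, 17, 18 is also 9).

**Three steps most likely to fail**

1. Step 5 (regiochemistry of ortho-formylation: attack between OH and OAr would give the wrong isomer). Fallback: reverse the order. Formylate orcinol 4 first (Vilsmeier–Haack, giving 2,4-dihydroxy-6-methylbenzaldehyde with the carbon already between OH and CH3), then arylate the non-chelated 4-OH selectively (Chan–Lam with the boronic acid made from 3) to reach 7.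
2. Step 15 (competing lithiation of the ArOCH2Ph group or of the ring position between OBn and Cl, or a sluggish 1,2-shift at the hindered centre). Fallback: set the carbinol by Sharpless asymmetric epoxidation instead. Ketone 15 is taken by HWE olefination and DIBAL to the (E)-allylic alcohol, then epoxidation (tartrate chosen by the mnemonic), Red-Al opening to the 1,3-diol, primary tosylation and isobutyl cuprate displacement to give 20.
3. Step 17 (the electron-rich, 2,6-disubstituted benzylic chloride 10 may solvolyse or homocouple before cross-coupling). Fallback: reverse the polarity. Convert 10 to the benzylic zinc chloride (Zn, LiCl) and Negishi-couple it directly with aryl chloride 20 (Pd/SPhos, tertiary OH transiently silylated), which also removes step 16.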